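Abbreviations: TBS = tert-butyldimethylsilyl, TES = triethylsilyl, PMB = 4-methoxybenzyl, DBU = 1,8-diazabicyclo[5.4.0]undec-7-ene, DMPU = N,N′-dimethylpropyleneurea. Ring compounds are named with the ring numbering of the target (C1–C6); β is the face of the C1 vinyl group, α the opposite face.

## Analysis of the target

The target is a cyclohexane that is substituted at every ring atom but one. With the ring numbered C1 (quaternary, methyl and vinyl), C2 (CH2), C3 (acyloxy), C4 (1-carboxyvinyl), C5 (hydroxyl) and C6 (3-hydroxyprop-1-en-2-yl), the five contiguous atoms C3–C4–C5–C6–C1 are stereocentres. The C4 and C6 side chains and the C5 hydroxyl lie on the β face with the C1 vinyl group, whereas the C3 oxygen and the C1 methyl are α; in the chair everything is equatorial except the C5 hydroxyl and the C1 vinyl group, which stand syn-axial. The sensitive groups are the C4 acrylic acid cis to the C5 hydroxyl (a Michael acceptor and a γ-hydroxy acid that closes to the α-methylene-γ-butyrolactone under acid), the (Z)-4-acetoxy-2-methylbut-2-enoate at C3 (Z to E isomerisation; an allylic acetate labile to base and to zerovalent palladium) and the free primary allylic alcohol of the C6 arm. The hard points are the quaternary C1 next to the C6 methine, the cis triad C4–C5–C6, and four oxygen functions that must be acylated or released one at a time, ending with a deprotection that does not lactonise the product. The strategy rests on C2: it is a bare methylene between C1, whose vinyl group is what an allylsilane leaves behind once its γ-carbon has formed a bond, and C3, whose oxygen marks it as the oxygen-bearing carbon of an enol ether, so that in the open chain C1 and C2 are both nucleophilic alkene carbons and their union needs an oxidative reversal of polarity. The C5 oxygen, 1,3 to both C1 and C3, can come from the chiral pool, steer the ring closure at C1 and then the reduction at C3, and only afterwards be oxidised to the ketone that activates C4 and C6.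

## Retrosynthetic reasoning

Final unveiling. 45 is taken back to 44, in which two silyl ethers are still in place, and 44 to the tert-butyl ester 42. The ester is cut first and under aprotic conditions, while the C5 oxygen is still silylated, so that the free acid never meets a free cis hydroxyl in acid; the last step then only has to remove silicon near neutrality.

C3 ester. The acyl–oxygen bond of the C3 ester in 42 is cut, giving alcohol 31 and acid 40; 31 is the PMB ether 30 with its C3 oxygen released. This is done late because the Z enoate and its allylic acetate survive neither enolate chemistry nor hydride. Acid 40 goes back through its tert-butyl ester 39 to the C2=C3 olefination of aldehyde 38 with phosphonate 35; 38 comes from diacetate 36, and 35 from 33, which is made from 17 and 32. The forward olefination has to be Z-selective.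

Acrylate methylene. The exocyclic C=CH2 of the C4 arm in 30 is cut back, through Mannich base 28, to the acetate arm of 26. Methylenating after the ring ketone has gone leaves the ester α-carbon as the only acidic site.

C5 carbinol. 26 is the silyl ether of 25, and 25 comes from ketone 24; the forward reduction must deliver hydride to the α face, which the axial C1 vinyl group leaves as the only open side.

C6–alkenyl bond. The bond in 24 between C6 and the sp2 carbon of the side chain is cut, giving the regiodefined enol silane 20 and alkenyl bromide 22, itself made from 21. C6 is a neopentyl α-carbon, so a palladium-mediated enolate coupling is preferred to any SN2 process; it is placed after the C4 alkylation because the α-alkenyl ketone is far more acidic than its precursor.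

C4–CH2 bond. 20 is the enol silane of 19, and 19 is cut between C4 and the acetate carbon to ketone 16 and bromoacetate 17. Of the two α-carbons of 16 only C4 is not neopentyl, and the equatorial 4β position is also the stable one.

Oxidation-state relay. 16 goes back through 15 and 14 to alcohol 13 and ketone 12: the C3 carbinol has to be set while the C5 silyloxy group still locks the chair with the C1 methyl axial, and only then may C5 be oxidised. 12 is the hydrolysis product of ketal 11.

Key disconnection C1–C2. 11 is opened between C1 and C2 to the acyclic enol ether–allylsilane 10. No other ring bond joins two carbons that are both alkene termini of electron-rich olefins; the cut removes the ring and the quaternary centre at once and leaves a chain with a single stereocentre.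

Precursor. 10 is traced to the cyclic silyl ether 8, whose seven-membered ring fixes the Z geometry of the allylsilane; 8 comes from ester 7 by carbonyl methylenation (this carbon becomes C2), 7 from diene 6 by ring-closing metathesis, and 6 from alcohol 4 and chlorosilane 5. 4 arises from epoxide 2 and Grignard reagent 3, and 2 from the chiral-pool chlorohydrin 1.

## Alternatives that were turned down

Alternative 1: The C1–CH and C6–C bonds are cut together. Irradiation of the 3-methylcyclohexenone A1 with the propargyl ether A2 would close a cyclobutene on the enone double bond and give the cis-fused photoadduct A3; a later ring-opening cross-metathesis of its cyclobutene would unmask the vinyl and 2-propenyl groups. In its favour, C1, C6 and their cis relation are set in one step, and the C6 side chain arrives without the neopentyl enolate coupling that the chosen route needs; on that point it is the stronger plan. Against it: the head-to-head versus head-to-tail orientation of a terminal alkyne on an enone is not reliably controlled. Facial selectivity at C1 depends on stereocentres two and three bonds away. A1 carries its silyloxy group β to the ketone next to an acidic C4–H, so it can lose that group and aromatise. The C3/C4 pair of A1 must still be built first. The chosen strategy offers instead a ring closure whose regiochemistry is dictated by silicon and whose one new stereocentre is set by a chair from a cheap pool alcohol.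

Alternative 2: The C4–CH2 bond is cut with the ring already in place. A bromoacetal tethered to the C5 oxygen of cyclohexene A4 would add as a radical to C4 (5-exo), and the resulting C3 radical would be trapped by oxygen to give lactol acetal A5. The tether guarantees both the site and the cis C4/C5 relation, which the chosen route obtains less securely by an intermolecular enolate alkylation; here the alternative is stronger. Against it: the C3 configuration results from an untethered radical capture and is not enforced. A4 already contains C1, C5 and C6, so the quaternary centre and the C6 arm, the hardest part, are pushed into the precursor. Later the acetal carbon of A5 has to be raised to the acid oxidation level and its ring to the C5 oxygen opened while the C3 ester is in place. The chosen strategy solves the ring and C1 first and keeps the acid as an open-chain ester throughout.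

Alternative 3: The C4–C5 bond is cut. Reductive metalation of the allylic bromide in the open-chain aldehyde A6 with CrCl2 would make the 2-(bromomethyl)alkenoate nucleophilic at its γ-carbon C4, which adds to the C5 aldehyde, closes the ring and creates the acrylate double bond in one step, giving cyclohexanol A7. This is more step-economic in the endgame than the alkylation, reduction and methylenation sequence of the chosen route, and it is stronger there. Against it: A6 is an open chain in which the quaternary C1 and the adjacent C6 methine (α to an aldehyde and allylic, hence prone to epimerise and conjugate) must be set acyclically. The all-cis C4–C5–C6 triad with an axial C5 oxygen is not the obvious outcome of a closed chair transition state. The metal alkoxide formed at C5 on the way to A7 sits cis to the ester and would be expected to lactonise. The chosen strategy creates only one stereocentre in its ring closure and introduces C4 and C6 on a conformationally defined ketone.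

Key step: step 7

Remark on the chemistry: the allylsilane of 10 is carried as its Z isomer (CH2SiMe3 cis to the C6 methylene), because only this geometry makes allylic strain force the alkene arm pseudo-equatorial in the ring-closing chair; with the E isomer methyl and alkene arm would be nearly equivalent. The chlorohydrin is used as its methyl ester so that carbonyl methylenation gives the methoxyalkene directly.

## Route

Step 1
Reactants: 1 methyl (3R)-4-chloro-3-hydroxybutanoate
Product: 2 methyl [(2R)-oxiran-2-yl]acetate
Conditions: Ag2O, 1,2-dimethoxyethane, 60 °C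
Reagents that add atoms: none
Why: Intramolecular Williamson closure of the chlorohydrin under silver assistance; the non-basic oxide avoids E1cB opening of the β,γ-epoxy ester, and the stereocentre is not touched.

Step 2
Reactants: 2 methyl [(2R)-oxiran-2-yl]acetate; 3 isopropenylmagnesium bromide
Product: 4 methyl (3S)-3-hydroxy-5-methylhex-5-enoate
Conditions: CuI (10 mol%), THF, −40 to −20 °C; aq. NH4Cl
Reagents that add atoms: none
Why: Copper-catalysed Grignard opening of the terminal epoxide at its CH2 carbon (SN2) is faster than addition to the ester at this temperature; the carbinol centre is retained and only its descriptor changes.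

Step 3
Reactants: 4 methyl (3S)-3-hydroxy-5-methylhex-5-enoate; 5 allyl(chloro)dimethylsilane
Product: 6 methyl (3S)-3-{[dimethyl(prop-2-en-1-yl)silyl]oxy}-5-methylhex-5-enoate
Conditions: imidazole, CH2Cl2, 0 °C to rt
Reagents that add atoms: none
Why: Silylation of the secondary alcohol; the silicon carries the allyl group whose two inner carbons become the vinyl group, and it tethers that group for metathesis.

Step 4
Reactants: 6 methyl (3S)-3-{[dimethyl(prop-2-en-1-yl)silyl]oxy}-5-methylhex-5-enoate
Product: 7 methyl [(7S)-2,2,5-trimethyl-2,3,6,7-tetrahydro-1,2-oxasilepin-7-yl]acetate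
Conditions: second-generation Grubbs catalyst (5 mol%), CH2Cl2 (0.01 M), 40 °C
Reagents that add atoms: none
Why: Silicon-tethered ring-closing metathesis of the allylsilane terminus with the 1,1-disubstituted alkene; the seven-membered ring can only hold the Z trisubstituted alkene, which fixes the allylsilane geometry.

Step 5
Reactants: 7 methyl [(7S)-2,2,5-trimethyl-2,3,6,7-tetrahydro-1,2-oxasilepin-7-yl]acetate
Product: 8 (7S)-7-(2-methoxyprop-2-en-1-yl)-2,2,5-trimethyl-2,3,6,7-tetrahydro-1,2-oxasilepine
Conditions: Cp2TiMe2 (3 equiv), toluene, 70 °C, dark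
Reagents that add atoms: dimethyltitanocene, C[Ti](C)(C1C=CC=C1)C1C=CC=C1
Why: Petasis methylenation turns the methyl ester directly and regiospecifically into the 2-methoxyalkene (its new CH2 is ring carbon C2); the neutral titanium carbene leaves the β-silyloxy group and the trisubstituted alkene alone.

Step 6
Reactants: 8 (7S)-7-(2-methoxyprop-2-en-1-yl)-2,2,5-trimethyl-2,3,6,7-tetrahydro-1,2-oxasilepine
Product: 10 tert-butyl{[(4S,6Z)-2-methoxy-6-methyl-8-(trimethylsilyl)octa-1,6-dien-4-yl]oxy}dimethylsilane, via lithium alkoxide 9 (not isolated)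
Conditions: MeLi, Et2O/THF, 0 °C; then TBSCl, DMPU, 0 °C to rt
Reagents that add atoms: methyllithium, [Li]C; tert-butyldimethylsilyl chloride, CC(C)(C)[Si](C)(C)Cl
Why: Nucleophilic substitution at silicon by methyllithium opens the cyclic silyl ether to the (Z)-allyltrimethylsilane and the C5 alkoxide, which is silylated in the same flask; the medium stays basic, as the enol ether requires.

Step 7
Reactants: 10 tert-butyl{[(4S,6Z)-2-methoxy-6-methyl-8-(trimethylsilyl)octa-1,6-dien-4-yl]oxy}dimethylsilane
Product: 11 5β-(TBS-oxy)-3,3-dimethoxy-1α-methyl-1β-vinylcyclohexane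
Conditions: reticulated vitreous carbon anode, Pt cathode, undivided cell, constant current (2.2 F/mol), LiClO4 (0.1 M), 2,6-lutidine, MeOH/THF 1:4, rt
Reagents that add atoms: methanol, CO
Why: Proposed new method: anodic oxidation of the enol ether–allylsilane pair should give a radical cation in which C2, the oxygen-free terminus of the enol ether, is electrophilic; the allylsilane attacks it through its γ-carbon C1, the only mode that leaves the charge β to silicon, and a second electron transfer, methanol capture of the C3 oxocarbenium ion and loss of the silyl group then give the ketal and the vinyl group. The closest known reaction type is the intramolecular anodic coupling of enol ethers with trisubstituted allylsilanes, which forms quaternary carbons; new here is that the tether leaves from the oxygen-bearing carbon of the enol ether, so that both of its carbons end up in the ring. The six-membered ring closes 6-exo with respect to the allylsilane and 6-endo with respect to the enol ether; bonding to the alkene CH would give a seven-membered ring without silicon stabilisation, and bonding at C3 a five-membered ring with an unstabilised primary radical. The new stereocentre C1 is controlled by C5 through a chair-like transition state with the silyloxy group equatorial and the alkene arm pseudo-equatorial, because in the Z allylsilane a pseudo-axial arm would press CH2SiMe3 against C5 (A(1,3) strain); methyl therefore goes axial and vinyl ends cis to the C5 oxygen. The step needs one-electron oxidation without protonation of the enol ether, which 2,6-lutidine secures, and ring closure faster than methanol capture of the open radical cation, which the chair geometry and the nucleophilic trisubstituted allylsilane should secure.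

Step 8
Reactants: 11 5β-(TBS-oxy)-3,3-dimethoxy-1α-methyl-1β-vinylcyclohexane
Product: 12 5β-(TBS-oxy)-1α-methyl-1β-vinylcyclohexan-3-one
Conditions: pyridinium p-toluenesulfonate (cat.), acetone/H2O, rt
Reagents that add atoms: water, O
Why: Mild acid hydrolysis of the dimethyl ketal; the weak acid spares the silyl ether and does not eliminate the β-silyloxy group.

Step 9
Reactants: 12 5β-(TBS-oxy)-1α-methyl-1β-vinylcyclohexan-3-one
Product: 13 5β-(TBS-oxy)-1α-methyl-1β-vinylcyclohexan-3α-ol
Conditions: LiBH(s-Bu)3, THF, −78 °C; aq. NH4Cl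
Reagents that add atoms: none
Why: The equatorial C5 silyloxy group holds the chair with the C1 methyl axial and syn to the axial trajectory at C3, so the bulky hydride enters equatorially (as with 3,3,5-trimethylcyclohexanone) and should give the axial 3α alcohol, trans to the C5 oxygen.

Step 10
Reactants: 13 5β-(TBS-oxy)-1α-methyl-1β-vinylcyclohexan-3α-ol
Product: 14 5β-(TBS-oxy)-3α-(PMB-oxy)-1α-methyl-1β-vinylcyclohexane
Conditions: NaH, 4-methoxybenzyl chloride, Bu4NI (cat.), DMF, 0 °C to rt
Reagents that add atoms: 4-methoxybenzyl chloride, COc1ccc(CCl)cc1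
Why: Williamson etherification; an ether is chosen because this oxygen will sit β to the C5 ketone and must be a poor leaving group, and the trans-1,3 relation of the two oxygens excludes silyl migration.

Step 11
Reactants: 14 5β-(TBS-oxy)-3α-(PMB-oxy)-1α-methyl-1β-vinylcyclohexane
Product: 15 3α-(PMB-oxy)-1α-methyl-1β-vinylcyclohexan-5β-ol
Conditions: Bu4NF, THF, rt
Reagents that add atoms: none
Why: Fluoride cleavage of the secondary silyl ether; the benzyl-type ether and the alkenes are inert.

Step 12
Reactants: 15 3α-(PMB-oxy)-1α-methyl-1β-vinylcyclohexan-5β-ol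
Product: 16 3α-(PMB-oxy)-1α-methyl-1β-vinylcyclohexan-5-one
Conditions: Dess–Martin periodinane, NaHCO3, CH2Cl2, rt
Reagents that add atoms: none
Why: Buffered Dess–Martin oxidation; the near-neutral conditions avoid β-elimination of the C3 ether from the new ketone.

Step 13
Reactants: 16 3α-(PMB-oxy)-1α-methyl-1β-vinylcyclohexan-5-one; 17 tert-butyl bromoacetate
Product: 19 4β-(2-tert-butoxy-2-oxoethyl)-3α-(PMB-oxy)-1α-methyl-1β-vinylcyclohexan-5-one, via lithium enolate 18 (not isolated)
Conditions: LiN(i-Pr)2, THF, −78 °C; then 17, DMPU, −78 to −40 °C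
Reagents that add atoms: none
Why: Kinetic enolate alkylation; deprotonation should occur at C4 because C6 is neopentyl (compare 3,3-dimethylcyclohexanone) and the β-oxygen acidifies C4–H, and the electrophile should enter anti to the side of the C3 ether to give the 4β (equatorial, also the more stable) isomer; the cold lithium enolate and the equatorial ether disfavour E1cB loss of the alkoxide.

Step 14
Reactants: 19 4β-(2-tert-butoxy-2-oxoethyl)-3α-(PMB-oxy)-1α-methyl-1β-vinylcyclohexan-5-one
Product: 20 tert-butyl [3α-(PMB-oxy)-1α-methyl-5-(trimethylsilyloxy)-1β-vinylcyclohex-5-en-4β-yl]acetate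
Conditions: LiN(i-Pr)2 added to 19 and Me3SiCl, THF, −78 °C (in situ quench)
Reagents that add atoms: chlorotrimethylsilane, C[Si](C)(C)Cl
Why: Kinetic enol silane formation at the C6 methylene and not at the C4 methine; the in situ quench prevents enolate equilibration, and the ketone is deprotonated far faster than the tert-butyl ester.

Step 15
Reactants: 21 2-bromoprop-2-en-1-ol
Product: 22 [(2-bromoprop-2-en-1-yl)oxy](tert-butyl)dimethylsilane
Conditions: TBSCl, imidazole, DMF, rt
Reagents that add atoms: tert-butyldimethylsilyl chloride, CC(C)(C)[Si](C)(C)Cl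
Why: Standard silylation of the primary allylic alcohol to give the alkenyl bromide partner.

Step 16
Reactants: 20 tert-butyl [3α-(PMB-oxy)-1α-methyl-5-(trimethylsilyloxy)-1β-vinylcyclohex-5-en-4β-yl]acetate; 22 [(2-bromoprop-2-en-1-yl)oxy](tert-butyl)dimethylsilane
Product: 24 4β-(2-tert-butoxy-2-oxoethyl)-6β-[3-(TBS-oxy)prop-1-en-2-yl]-3α-(PMB-oxy)-1α-methyl-1β-vinylcyclohexan-5-one, via tributyltin enolate 23 (not isolated)
Conditions: Pd2(dba)3 (5 mol%), P(t-Bu)3 (12 mol%), Bu3SnF, toluene, 80 °C; then DBU (0.2 equiv), CH2Cl2, rt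
Reagents that add atoms: none
Why: Palladium-catalysed α-alkenylation of a ketone through its regiodefined tin enolate (fluoride-promoted enol silane–alkenyl bromide coupling) forms the C6–C(sp2) bond without strong base, so neither the ester nor the β-alkoxy ketone is disturbed; the doubly activated C6–H lets catalytic DBU settle the new centre in the equatorial 6β position, which is also the side opened by protonation anti to the axial C1 vinyl group.

Step 17
Reactants: 24 4β-(2-tert-butoxy-2-oxoethyl)-6β-[3-(TBS-oxy)prop-1-en-2-yl]-3α-(PMB-oxy)-1α-methyl-1β-vinylcyclohexan-5-one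
Product: 25 4β-(2-tert-butoxy-2-oxoethyl)-6β-[3-(TBS-oxy)prop-1-en-2-yl]-3α-(PMB-oxy)-1α-methyl-1β-vinylcyclohexan-5β-ol
Conditions: LiBH(s-Bu)3, THF, −78 °C; aq. NH4Cl
Reagents that add atoms: none
Why: In the chair with all three side chains equatorial the C1 vinyl group is axial and blocks the β face of the carbonyl, so the hindered hydride should attack equatorially and give the axial 5β alcohol, cis to both neighbours; the tert-butyl ester does not lactonise with the alkoxide at this temperature.

Step 18
Reactants: 25 4β-(2-tert-butoxy-2-oxoethyl)-6β-[3-(TBS-oxy)prop-1-en-2-yl]-3α-(PMB-oxy)-1α-methyl-1β-vinylcyclohexan-5β-ol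
Product: 26 4β-(2-tert-butoxy-2-oxoethyl)-6β-[3-(TBS-oxy)prop-1-en-2-yl]-3α-(PMB-oxy)-5β-(TES-oxy)-1α-methyl-1β-vinylcyclohexane
Conditions: Et3SiOTf, 2,6-lutidine, CH2Cl2, −78 to 0 °C
Reagents that add atoms: triethylsilyl trifluoromethanesulfonate, CC[Si](CC)(CC)OS(=O)(=O)C(F)(F)F
Why: The silyl triflate caps the hindered axial alcohol; from here on the C5 oxygen cannot lactonise with the C4 ester or acid.

Step 19
Reactants: 26 4β-(2-tert-butoxy-2-oxoethyl)-6β-[3-(TBS-oxy)prop-1-en-2-yl]-3α-(PMB-oxy)-5β-(TES-oxy)-1α-methyl-1β-vinylcyclohexane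
Product: 28 tert-butyl 3-(dimethylamino)-2-{6β-[3-(TBS-oxy)prop-1-en-2-yl]-3α-(PMB-oxy)-5β-(TES-oxy)-1α-methyl-1β-vinylcyclohex-4β-yl}propanoate, via lithium ester enolate 27 (not isolated)
Conditions: LiN(i-Pr)2, THF, −78 °C; then CH2=NMe2+ I− (Eschenmoser's salt), −78 °C to rt
Reagents that add atoms: Eschenmoser's salt, C=[N+](C)C.[I-]
Why: Mannich reaction of the ester enolate, now the only acidic site, with the iminium salt; the configuration of the new α-carbon is irrelevant because it becomes sp2.

Step 20
Reactants: 28 tert-butyl 3-(dimethylamino)-2-{6β-[3-(TBS-oxy)prop-1-en-2-yl]-3α-(PMB-oxy)-5β-(TES-oxy)-1α-methyl-1β-vinylcyclohex-4β-yl}propanoate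
Product: 30 4β-(3-tert-butoxy-3-oxoprop-1-en-2-yl)-6β-[3-(TBS-oxy)prop-1-en-2-yl]-3α-(PMB-oxy)-5β-(TES-oxy)-1α-methyl-1β-vinylcyclohexane, via trimethylammonium iodide 29 (not isolated)
Conditions: MeI, THF, rt; then DBU, CH2Cl2, rt
Reagents that add atoms: none
Why: Quaternisation of the Mannich base and E1cB elimination of trimethylamine give the α-methylene ester; this is the standard two-stage α-methylenation.

Step 21
Reactants: 30 4β-(3-tert-butoxy-3-oxoprop-1-en-2-yl)-6β-[3-(TBS-oxy)prop-1-en-2-yl]-3α-(PMB-oxy)-5β-(TES-oxy)-1α-methyl-1β-vinylcyclohexane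
Product: 31 4β-(3-tert-butoxy-3-oxoprop-1-en-2-yl)-6β-[3-(TBS-oxy)prop-1-en-2-yl]-5β-(TES-oxy)-1α-methyl-1β-vinylcyclohexan-3α-ol
Conditions: DDQ, CH2Cl2/pH 7 buffer, 0 °C
Reagents that add atoms: none
Why: Oxidative cleavage of the PMB ether by hydride abstraction; silyl ethers, the acrylate and the unactivated alkenes are not oxidised.

Step 22
Reactants: 17 tert-butyl bromoacetate; 32 diphenyl phosphite
Product: 33 tert-butyl (diphenoxyphosphoryl)acetate
Conditions: Et3N, CH2Cl2, 0 °C to rt
Reagents that add atoms: none
Why: Michaelis–Becker alkylation of the phosphite at phosphorus by the activated primary bromide gives the diaryl phosphonoacetate.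

Step 23
Reactants: 33 tert-butyl (diphenoxyphosphoryl)acetate
Product: 35 tert-butyl 2-(diphenoxyphosphoryl)propanoate, via sodium phosphonate carbanion 34 (not isolated)
Conditions: NaH (1.0 equiv), DMSO/THF, 0 °C; then MeI (1.0 equiv)
Reagents that add atoms: iodomethane, CI
Why: C-methylation of the stabilised carbanion; one equivalent each of base and iodide limits dialkylation.

Step 24
Reactants: 36 (2Z)-but-2-ene-1,4-diyl diacetate
Product: 38 2-oxoethyl acetate, via ozonide 37 (not isolated)
Conditions: O3, CH2Cl2, −78 °C; then Me2S, −78 °C to rt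
Reagents that add atoms: ozone, [O-][O+]=O
Why: Ozonolysis of the symmetrical alkene with reductive work-up gives two equivalents of the acetoxy aldehyde.

Step 25
Reactants: 35 tert-butyl 2-(diphenoxyphosphoryl)propanoate; 38 2-oxoethyl acetate
Product: 39 tert-butyl (2Z)-4-acetoxy-2-methylbut-2-enoate
Conditions: NaI, DBU, THF, −78 to 0 °C
Reagents that add atoms: none
Why: Horner–Wadsworth–Emmons olefination with a diaryl phosphonate (Ando variant): the electron-poor aryloxy groups make elimination from the first-formed adduct fast, so the kinetic Z trisubstituted enoate should result; the mild base leaves the acetate intact.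

Step 26
Reactants: 39 tert-butyl (2Z)-4-acetoxy-2-methylbut-2-enoate
Product: 40 (2Z)-4-acetoxy-2-methylbut-2-enoic acid
Conditions: CF3CO2H, CH2Cl2, 0 °C to rt
Reagents that add atoms: none
Why: Acidolysis of the tert-butyl ester by alkyl–oxygen cleavage; the acetylated γ-oxygen cannot lactonise and the acetate is stable to the acid.

Step 27
Reactants: 40 (2Z)-4-acetoxy-2-methylbut-2-enoic acid; 31 4β-(3-tert-butoxy-3-oxoprop-1-en-2-yl)-6β-[3-(TBS-oxy)prop-1-en-2-yl]-5β-(TES-oxy)-1α-methyl-1β-vinylcyclohexan-3α-ol
Product: 42 3α-[(2Z)-4-acetoxy-2-methylbut-2-enoyloxy]-4β-(3-tert-butoxy-3-oxoprop-1-en-2-yl)-6β-[3-(TBS-oxy)prop-1-en-2-yl]-5β-(TES-oxy)-1α-methyl-1β-vinylcyclohexane, via mixed anhydride 41 (not isolated)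
Conditions: 2,4,6-trichlorobenzoyl chloride, Et3N, THF, 0 °C; then 31, DMAP, toluene, rt
Reagents that add atoms: none
Why: Yamaguchi esterification of the equatorial secondary alcohol; the preformed hindered mixed anhydride acylates quickly with little DMAP, which limits Z to E isomerisation of the angelate-type acid.

Step 28
Reactants: 42 3α-[(2Z)-4-acetoxy-2-methylbut-2-enoyloxy]-4β-(3-tert-butoxy-3-oxoprop-1-en-2-yl)-6β-[3-(TBS-oxy)prop-1-en-2-yl]-5β-(TES-oxy)-1α-methyl-1β-vinylcyclohexane
Product: 44 2-{3α-[(2Z)-4-acetoxy-2-methylbut-2-enoyloxy]-6β-[3-(TBS-oxy)prop-1-en-2-yl]-5β-(TES-oxy)-1α-methyl-1β-vinylcyclohex-4β-yl}prop-2-enoic acid, via trimethylsilyl ester 43 (not isolated)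
Conditions: Me3SiOTf, 2,6-lutidine, CH2Cl2, 0 °C to rt; pH 7 buffer
Reagents that add atoms: none
Why: Silyl triflate-mediated cleavage of the tert-butyl ester (carbonyl silylation, loss of isobutene) gives a silyl ester that hydrolyses on work-up; no protic acid is present and the C5 oxygen is still silylated, so the acid cannot lactonise, and the other esters have no tertiary alkyl group to lose.

Step 29
Reactants: 44 2-{3α-[(2Z)-4-acetoxy-2-methylbut-2-enoyloxy]-6β-[3-(TBS-oxy)prop-1-en-2-yl]-5β-(TES-oxy)-1α-methyl-1β-vinylcyclohex-4β-yl}prop-2-enoic acid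
Product: 45 target acid (CNP0261293.7)
Conditions: Bu4NF/AcOH (1:1), THF, 0 °C to rt; pH 5 phosphate buffer, cold extraction
Reagents that add atoms: none
Why: Buffered fluoride removes both silyl ethers while the acid is held as its carboxylate, which does not lactonise; the acetic acid buffer protects the acetate and the Z enoate from basic fluoride.

## Compound list

1 | methyl (3R)-4-chloro-3-hydroxybutanoate | COC(=O)C[C@@H](O)CCl | starting material
2 | methyl [(2R)-oxiran-2-yl]acetate | COC(=O)C[C@@H]1CO1 | intermediate
3 | isopropenylmagnesium bromide | C=C(C)[Mg]Br | starting material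
4 | methyl (3S)-3-hydroxy-5-methylhex-5-enoate | COC(=O)C[C@@H](O)CC(C)=C | intermediate
5 | allyl(chloro)dimethylsilane | C=CC[Si](C)(C)Cl | starting material
6 | methyl (3S)-3-{[dimethyl(prop-2-en-1-yl)silyl]oxy}-5-methylhex-5-enoate | COC(=O)C[C@@H](O[Si](C)(C)CC=C)CC(C)=C | intermediate
7 | methyl [(7S)-2,2,5-trimethyl-2,3,6,7-tetrahydro-1,2-oxasilepin-7-yl]acetate | COC(=O)C[C@@H]1CC(C)=CC[Si](C)(C)O1 | intermediate
8 | (7S)-7-(2-methoxyprop-2-en-1-yl)-2,2,5-trimethyl-2,3,6,7-tetrahydro-1,2-oxasilepine | C=C(OC)C[C@@H]1CC(C)=CC[Si](C)(C)O1 | intermediate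
9 | lithium (4S,6Z)-2-methoxy-6-methyl-8-(trimethylsilyl)octa-1,6-dien-4-olate | C=C(OC)C[C@@H]([O-])C/C(C)=C\C[Si](C)(C)C.[Li+] | intermediate
10 | tert-butyl{[(4S,6Z)-2-methoxy-6-methyl-8-(trimethylsilyl)octa-1,6-dien-4-yl]oxy}dimethylsilane | C=C(OC)C[C@@H](O[Si](C)(C)C(C)(C)C)C/C(C)=C\C[Si](C)(C)C | intermediate
11 | 5β-(TBS-oxy)-3,3-dimethoxy-1α-methyl-1β-vinylcyclohexane | C=C[C@@]1(C)CC(OC)(OC)C[C@@H](O[Si](C)(C)C(C)(C)C)C1 | intermediate
12 | 5β-(TBS-oxy)-1α-methyl-1β-vinylcyclohexan-3-one | C=C[C@@]1(C)CC(=O)C[C@@H](O[Si](C)(C)C(C)(C)C)C1 | intermediate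
13 | 5β-(TBS-oxy)-1α-methyl-1β-vinylcyclohexan-3α-ol | C=C[C@@]1(C)C[C@H](O)C[C@@H](O[Si](C)(C)C(C)(C)C)C1 | intermediate
14 | 5β-(TBS-oxy)-3α-(PMB-oxy)-1α-methyl-1β-vinylcyclohexane | C=C[C@@]1(C)C[C@H](OCc2ccc(OC)cc2)C[C@@H](O[Si](C)(C)C(C)(C)C)C1 | intermediate
15 | 3α-(PMB-oxy)-1α-methyl-1β-vinylcyclohexan-5β-ol | C=C[C@@]1(C)C[C@H](OCc2ccc(OC)cc2)C[C@@H](O)C1 | intermediate
16 | 3α-(PMB-oxy)-1α-methyl-1β-vinylcyclohexan-5-one | C=C[C@@]1(C)C[C@H](OCc2ccc(OC)cc2)CC(=O)C1 | intermediate
17 | tert-butyl bromoacetate | CC(C)(C)OC(=O)CBr | starting material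
18 | lithium C4=C5 enolate of 16 | C=C[C@@]1(C)C[C@H](OCc2ccc(OC)cc2)C=C([O-])C1.[Li+] | intermediate
19 | 4β-(2-tert-butoxy-2-oxoethyl)-3α-(PMB-oxy)-1α-methyl-1β-vinylcyclohexan-5-one | C=C[C@@]1(C)C[C@H](OCc2ccc(OC)cc2)[C@@H](CC(=O)OC(C)(C)C)C(=O)C1 | intermediate
20 | tert-butyl [3α-(PMB-oxy)-1α-methyl-5-(trimethylsilyloxy)-1β-vinylcyclohex-5-en-4β-yl]acetate | C=C[C@@]1(C)C[C@H](OCc2ccc(OC)cc2)[C@@H](CC(=O)OC(C)(C)C)C(O[Si](C)(C)C)=C1 | intermediate
21 | 2-bromoprop-2-en-1-ol | C=C(Br)CO | starting material
22 | [(2-bromoprop-2-en-1-yl)oxy](tert-butyl)dimethylsilane | C=C(Br)CO[Si](C)(C)C(C)(C)C | intermediate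
23 | tributyltin C5=C6 enolate of 19 | C=C[C@@]1(C)C[C@H](OCc2ccc(OC)cc2)[C@@H](CC(=O)OC(C)(C)C)C(O[Sn](CCCC)(CCCC)CCCC)=C1 | intermediate
24 | 4β-(2-tert-butoxy-2-oxoethyl)-6β-[3-(TBS-oxy)prop-1-en-2-yl]-3α-(PMB-oxy)-1α-methyl-1β-vinylcyclohexan-5-one | C=C[C@@]1(C)C[C@H](OCc2ccc(OC)cc2)[C@@H](CC(=O)OC(C)(C)C)C(=O)[C@H]1C(=C)CO[Si](C)(C)C(C)(C)C | intermediate
25 | 5β-alcohol from 24 | C=C[C@@]1(C)C[C@H](OCc2ccc(OC)cc2)[C@@H](CC(=O)OC(C)(C)C)[C@@H](O)[C@H]1C(=C)CO[Si](C)(C)C(C)(C)C | intermediate
26 | 5β-triethylsilyl ether of 25 | C=C[C@@]1(C)C[C@H](OCc2ccc(OC)cc2)[C@@H](CC(=O)OC(C)(C)C)[C@@H](O[Si](CC)(CC)CC)[C@H]1C(=C)CO[Si](C)(C)C(C)(C)C | intermediate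
27 | lithium ester enolate of 26 | C=C[C@@]1(C)C[C@H](OCc2ccc(OC)cc2)[C@@H](C=C([O-])OC(C)(C)C)[C@@H](O[Si](CC)(CC)CC)[C@H]1C(=C)CO[Si](C)(C)C(C)(C)C.[Li+] | intermediate
28 | Mannich base, tert-butyl 3-(dimethylamino)-2-(ring-4β-yl)propanoate (mixture at the α-carbon) | C=C[C@@]1(C)C[C@H](OCc2ccc(OC)cc2)[C@@H](C(CN(C)C)C(=O)OC(C)(C)C)[C@@H](O[Si](CC)(CC)CC)[C@H]1C(=C)CO[Si](C)(C)C(C)(C)C | intermediate
29 | trimethylammonium iodide of 28 | C=C[C@@]1(C)C[C@H](OCc2ccc(OC)cc2)[C@@H](C(C[N+](C)(C)C)C(=O)OC(C)(C)C)[C@@H](O[Si](CC)(CC)CC)[C@H]1C(=C)CO[Si](C)(C)C(C)(C)C.[I-] | intermediate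
30 | 4β-(3-tert-butoxy-3-oxoprop-1-en-2-yl)-6β-[3-(TBS-oxy)prop-1-en-2-yl]-3α-(PMB-oxy)-5β-(TES-oxy)-1α-methyl-1β-vinylcyclohexane | C=C[C@@]1(C)C[C@H](OCc2ccc(OC)cc2)[C@@H](C(=C)C(=O)OC(C)(C)C)[C@@H](O[Si](CC)(CC)CC)[C@H]1C(=C)CO[Si](C)(C)C(C)(C)C | intermediate
31 | 3α-alcohol from 30 | C=C[C@@]1(C)C[C@H](O)[C@@H](C(=C)C(=O)OC(C)(C)C)[C@@H](O[Si](CC)(CC)CC)[C@H]1C(=C)CO[Si](C)(C)C(C)(C)C | intermediate
32 | diphenyl phosphite | O=[PH](Oc1ccccc1)Oc1ccccc1 | starting material
33 | tert-butyl (diphenoxyphosphoryl)acetate | CC(C)(C)OC(=O)CP(=O)(Oc1ccccc1)Oc1ccccc1 | intermediate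
34 | sodium salt of 33 (carbanion) | CC(C)(C)OC(=O)[CH-]P(=O)(Oc1ccccc1)Oc1ccccc1.[Na+] | intermediate
35 | tert-butyl 2-(diphenoxyphosphoryl)propanoate (racemic) | CC(C(=O)OC(C)(C)C)P(=O)(Oc1ccccc1)Oc1ccccc1 | intermediate
36 | (2Z)-but-2-ene-1,4-diyl diacetate | CC(=O)OC/C=C\COC(C)=O | starting material
37 | 3,5-bis(acetoxymethyl)-1,2,4-trioxolane (ozonide) | CC(=O)OCC1OOC(COC(C)=O)O1 | intermediate
38 | 2-oxoethyl acetate | CC(=O)OCC=O | intermediate
39 | tert-butyl (2Z)-4-acetoxy-2-methylbut-2-enoate | CC(C)(C)OC(=O)/C(C)=C\COC(C)=O | intermediate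
40 | (2Z)-4-acetoxy-2-methylbut-2-enoic acid | OC(=O)/C(C)=C\COC(C)=O | intermediate
41 | (2Z)-4-acetoxy-2-methylbut-2-enoic 2,4,6-trichlorobenzoic anhydride | O=C(OC(=O)/C(C)=C\COC(C)=O)c1c(Cl)cc(Cl)cc1Cl | intermediate
42 | 3α-[(2Z)-4-acetoxy-2-methylbut-2-enoyloxy]-4β-(3-tert-butoxy-3-oxoprop-1-en-2-yl)-6β-[3-(TBS-oxy)prop-1-en-2-yl]-5β-(TES-oxy)-1α-methyl-1β-vinylcyclohexane | C=C[C@@]1(C)C[C@H](OC(=O)/C(C)=C\COC(C)=O)[C@@H](C(=C)C(=O)OC(C)(C)C)[C@@H](O[Si](CC)(CC)CC)[C@H]1C(=C)CO[Si](C)(C)C(C)(C)C | intermediate
43 | trimethylsilyl ester corresponding to 42 | C=C[C@@]1(C)C[C@H](OC(=O)/C(C)=C\COC(C)=O)[C@@H](C(=C)C(=O)O[Si](C)(C)C)[C@@H](O[Si](CC)(CC)CC)[C@H]1C(=C)CO[Si](C)(C)C(C)(C)C | intermediate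
44 | free acrylic acid with the C5 TES and primary TBS ethers | C=C[C@@]1(C)C[C@H](OC(=O)/C(C)=C\COC(C)=O)[C@@H](C(=C)C(=O)O)[C@@H](O[Si](CC)(CC)CC)[C@H]1C(=C)CO[Si](C)(C)C(C)(C)C | intermediate
45 | 2-{3α-[(2Z)-4-acetoxy-2-methylbut-2-enoyloxy]-5β-hydroxy-6β-(3-hydroxyprop-1-en-2-yl)-1α-methyl-1β-vinylcyclohex-4β-yl}prop-2-enoic acid (CNP0261293.7) | C=C[C@@]1(C)C[C@H](OC(=O)/C(C)=C\COC(C)=O)[C@@H](C(=C)C(=O)O)[C@@H](O)[C@H]1C(=C)CO | target

## Step count and least certain steps

Total: 29 steps. Longest linear sequence: 23 steps (steps 1–14, 16–21 and 27–29); steps 15 and 22–26 are side branches.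

Step 7 (key step). Most likely to go wrong: the allylsilane is oxidised instead of the enol ether and loses silicon with methanol capture, or methanol traps the open radical cation before the unprecedented endo-type closure; facial control at C1 may also be incomplete. Fallback by known chemistry, setting out from 10 and returning at 12: mild acid hydrolysis of the enol ether gives methyl ketone F1. Kinetic enolisation at the methyl group with LiN(SiMe3)2 and trifluoroacetylation with 2,2,2-trifluoroethyl trifluoroacetate give trifluoroacetyl ketone F2, and detrifluoroacetylative diazo transfer with methanesulfonyl azide and Et3N gives diazo ketone F3. Intramolecular cyclopropanation of the Z allylsilane alkene with Cu(acac)2 in hot toluene gives bicyclo[4.1.0]heptanone F4, in which the C1–C2 bond exists and CH2SiMe3 sits on the cyclopropane carbon. BF3·OEt2 at −78 °C then opens the activated cyclopropane bond with loss of silicon (silicon-assisted fragmentation) to the 3-methyl-3-vinyl ketone 12. The C1 configuration is again decided by the equatorial preference of the silyloxy group in the ring-forming step, and diastereomers can be separated at F4.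

Step 13. Most likely to go wrong: competing deprotonation at C6, a low facial preference at C4 (axial approach would give the 4α isomer) and E1cB loss of the C3 alkoxide if the enolate is warmed. Fallback in which C4 is set by protonation, from 16 back to 19: the same cold enolate 18 is added to tert-butyl glyoxylate to give aldol F5; dehydration through the mesylate (MeSO2Cl, Et3N) gives alkylidene keto ester F6; Zn in acetic acid reduces the ene-dicarbonyl alkene, and the enol is protonated in the acidic medium to the equatorial 4β ketone 19 without any alkoxide base.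

Step 16. Most likely to go wrong: slow transmetalation or reductive elimination at the neopentyl C6, migration of the tin enolate towards C4 with loss of the C3 ether, an unfavourable C6 epimer ratio after equilibration, or drift of the side-chain double bond into conjugation with the ketone during the base treatment. Fallback with reversed polarity, from 20 back to 24: N-bromosuccinimide converts the enol silane into α-bromo ketone F7; alkenylzinc chloride F8 (from 22 by bromine–lithium exchange with t-BuLi at −78 °C and immediate addition of ZnCl2) is coupled with F7 under NiCl2(dme)/bipyridine-type ligand catalysis. This radical-type coupling of secondary α-bromo ketones tolerates hindrance and does not need an enolate.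

Step 27. Most likely to go wrong: Z to E isomerisation of the acyl donor by reversible conjugate addition of DMAP, or slow acylation of the flanked alcohol. Fallback that builds the Z alkene on the substrate, from 31 back to 42: phosphono acid F9 (from 35 with CF3CO2H) is coupled to 31 with a carbodiimide to give phosphonate ester F10, which is olefinated with aldehyde 38 under the conditions of step 25.

Step 29. Most likely to go wrong: lactonisation of the cis γ-hydroxy acid during acidification or acyl migration under fluoride. Fallback in which the acid is released last under aprotic conditions, from 42 back to 45: HF·pyridine/pyridine removes both silyl ethers from 42 to give diol tert-butyl ester F11, which has no free acid. Me3SiOTf/2,6-lutidine then converts it into the tris-trimethylsilyl derivative F12 (silyl ester and two silyl ethers), and brief hydrolysis in pH 7 aqueous THF releases 45 without acid or fluoride.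

## Further compounds

F1 | step 7 | (4S,6Z)-4-(TBS-oxy)-6-methyl-8-(trimethylsilyl)oct-6-en-2-one | CC(=O)C[C@@H](O[Si](C)(C)C(C)(C)C)C/C(C)=C\C[Si](C)(C)C
F2 | step 7 | (6S,8Z)-6-(TBS-oxy)-1,1,1-trifluoro-8-methyl-10-(trimethylsilyl)dec-8-ene-2,4-dione | O=C(CC(=O)C[C@@H](O[Si](C)(C)C(C)(C)C)C/C(C)=C\C[Si](C)(C)C)C(F)(F)F
F3 | step 7 | (4S,6Z)-4-(TBS-oxy)-1-diazo-6-methyl-8-(trimethylsilyl)oct-6-en-2-one | [N-]=[N+]=CC(=O)C[C@@H](O[Si](C)(C)C(C)(C)C)C/C(C)=C\C[Si](C)(C)C
F4 | step 7 | 4β-(TBS-oxy)-6α-methyl-7-endo-[(trimethylsilyl)methyl]bicyclo[4.1.0]heptan-2-one (cyclopropane on the β face) | C[Si](C)(C)C[C@@H]2[C@@]1(C)[C@@H]2C(=O)C[C@@H](O[Si](C)(C)C(C)(C)C)C1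
F5 | step 13 | tert-butyl 2-hydroxy-2-[3α-(PMB-oxy)-1α-methyl-5-oxo-1β-vinylcyclohex-4-yl]acetate (diastereomer mixture) | C=C[C@@]1(C)C[C@H](OCc2ccc(OC)cc2)C(C(O)C(=O)OC(C)(C)C)C(=O)C1
F6 | step 13 | tert-butyl (2E)-2-[3α-(PMB-oxy)-1α-methyl-5-oxo-1β-vinylcyclohexan-4-ylidene]acetate | C=C[C@@]1(C)C[C@H](OCc2ccc(OC)cc2)/C(=C\C(=O)OC(C)(C)C)C(=O)C1
F7 | step 16 | 6-bromo-4β-(2-tert-butoxy-2-oxoethyl)-3α-(PMB-oxy)-1α-methyl-1β-vinylcyclohexan-5-one (mixture at C6) | C=C[C@@]1(C)C[C@H](OCc2ccc(OC)cc2)[C@@H](CC(=O)OC(C)(C)C)C(=O)C1Br
F8 | step 16 | [3-(TBS-oxy)prop-1-en-2-yl]zinc chloride | C=C(CO[Si](C)(C)C(C)(C)C)[Zn]Cl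
F9 | step 27 | 2-(diphenoxyphosphoryl)propanoic acid | CC(C(=O)O)P(=O)(Oc1ccccc1)Oc1ccccc1
F10 | step 27 | 3α-[2-(diphenoxyphosphoryl)propanoyloxy] ester of 31 | C=C[C@@]1(C)C[C@H](OC(=O)C(C)P(=O)(Oc2ccccc2)Oc2ccccc2)[C@@H](C(=C)C(=O)OC(C)(C)C)[C@@H](O[Si](CC)(CC)CC)[C@H]1C(=C)CO[Si](C)(C)C(C)(C)C
F11 | step 29 | tert-butyl ester of the target (both hydroxyls free) | C=C[C@@]1(C)C[C@H](OC(=O)/C(C)=C\COC(C)=O)[C@@H](C(=C)C(=O)OC(C)(C)C)[C@@H](O)[C@H]1C(=C)CO
F12 | step 29 | trimethylsilyl ester bis(trimethylsilyl) ether of the target | C=C[C@@]1(C)C[C@H](OC(=O)/C(C)=C\COC(C)=O)[C@@H](C(=C)C(=O)O[Si](C)(C)C)[C@@H](O[Si](C)(C)C)[C@H]1C(=C)CO[Si](C)(C)C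
A1 | alternative 1 | tert-butyl [5-(TBS-oxy)-3-methyl-1-oxocyclohex-2-en-6-yl]acetate (photo-substrate, enone numbering; ring numbering of the target: C1=C6 enone, C5 ketone) | CC1=CC(=O)[C@H](CC(=O)OC(C)(C)C)[C@@H](O[Si](C)(C)C(C)(C)C)C1
A2 | alternative 1 | 1-methoxy-4-[(prop-2-yn-1-yloxy)methyl]benzene | C#CCOCc1ccc(OC)cc1
A3 | alternative 1 | cis-fused bicyclo[4.2.0]oct-7-en-2-one photoadduct | C2[C@@]1(C)C[C@H](O[Si](C)(C)C(C)(C)C)[C@@H](CC(=O)OC(C)(C)C)C(=O)[C@H]1C=2COCc3ccc(OC)cc3
A4 | alternative 2 | bromoacetal of the C5 alcohol of the C3=C4 cyclohexene | C=C[C@@]1(C)CC=C[C@@H](OC(CBr)OCC)[C@H]1C(=C)CO[Si](C)(C)C(C)(C)C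
A5 | alternative 2 | cis-fused lactol ethyl acetal with free C3 hydroxyl | C=C[C@@]1(C)C[C@H](O)[C@H]2C[C@@H](OCC)O[C@H]2[C@H]1C(=C)CO[Si](C)(C)C(C)(C)C
A6 | alternative 3 | open-chain C5 aldehyde with (Z)-2-(bromomethyl)alkenoate | C=C[C@@](C)(C[C@H](OCc1ccc(OC)cc1)/C=C(\CBr)C(=O)OCC[Si](C)(C)C)[C@@H](C=O)C(=C)CO[Si](C)(C)C(C)(C)C
A7 | alternative 3 | fully substituted cyclohexanol with α-methylene ester | C=C[C@@]1(C)C[C@H](OCc2ccc(OC)cc2)[C@@H](C(=C)C(=O)OCC[Si](C)(C)C)[C@@H](O)[C@H]1C(=C)CO[Si](C)(C)C(C)(C)C
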